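**Retrosynthetic overview**
1. The target is a cis-(2R,3R)-2-aryl-3-hydroxymethyl-2,3-dihydrobenzofuran (ring A plus the furan ring O1–C2–C3–C3a–C7a) whose ring B carries the erythro (7''R,8''S) guaiacylglycerol (ring C) as an 8''-O-aryl ether. The dihydrofuran ring is the only ring made in the route and is closed last, at O1–C7a, by palladium-catalysed etherification of the free C2–OH with C7a–Br (24 → 25); global desilylation then gives the target.
2. Enabling feature: in 24 the bromine sits on C7a of ring A, between the C7 methoxy and C3a, and the C2 oxygen is three atoms away (C2–C3–C3a–C7a), so a six-membered palladacycle can form. Closing at the aromatic carbon leaves C2 and C3 untouched, so the acyclic anti diol becomes the cis ring; a closure at C2 would pass through the benzylic cation and drift to trans.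
3. C2–C3 bond and both ring stereocentres: magnesium-catalysed anti-aldol of the N-arylacetyl oxazolidinone 20 (ring A) with aldehyde 13 (rings B and C), then LiBH4.
4. 20: 2-(2-bromo-3-methoxyphenyl)acetic acid, auxiliary, iridium C–H borylation at C5, rhodium conjugate addition to methyl acrylate.
5. 13: C8''–O by Mitsunobu inversion of methyl (R)-glycerate with 4-bromo-2,6-dimethoxyphenol; C7'' by Weinreb ketone synthesis and chelation-controlled Zn(BH4)2 reduction; Br to CHO by lithiation and DMF.

Key step: step 15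

Remark: read from the SMILES, the C2 aryl and C3 hydroxymethyl groups are cis (2R,3R) and the glycerol unit is erythro (7''R,8''S). Atom numbers are those of the dihydrobenzofuran (ring A = its benzo ring), ring B is the 2,6-dimethoxyphenoxy ring, ring C the guaiacyl ring, C7''–C9'' the glycerol chain. Acid 14 is taken as a catalogue compound.
Abbreviation used in names: Ar* = 4-{[(1R,2S)-1,3-bis(tert-butyldimethylsilyloxy)-1-[3-methoxy-4-(triisopropylsilyloxy)phenyl]propan-2-yl]oxy}-3,5-dimethoxyphenyl (the protected ring B/ring C unit).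

Step 1
Reactants: 1 methyl (R)-2,3-dihydroxypropanoate
Product: 2 methyl (R)-3-(tert-butyldimethylsilyloxy)-2-hydroxypropanoate
Conditions: TBSCl (1.05 equiv), imidazole, CH2Cl2, 0 °C
Reagents that add atoms: tert-butyldimethylsilyl chloride, CC(C)(C)[Si](C)(C)Cl
Why: Selective silyl ether formation, since the primary hydroxyl silylates much faster than the hindered, less nucleophilic α-hydroxy ester OH; the stereocentre is not touched.

Step 2
Reactants: 2 methyl (R)-3-(tert-butyldimethylsilyloxy)-2-hydroxypropanoate; 3 4-bromo-2,6-dimethoxyphenol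
Product: 4 methyl (S)-2-(4-bromo-2,6-dimethoxyphenoxy)-3-(tert-butyldimethylsilyloxy)propanoate
Conditions: PPh3, DIAD, THF, 0 °C to rt
Reagents that add atoms: none
Why: Mitsunobu etherification of an α-hydroxy ester by a phenol is an SN2 displacement of the oxyphosphonium group, so C2 inverts from R to S and becomes C8'' of the target.

Step 3
Reactants: 4 methyl (S)-2-(4-bromo-2,6-dimethoxyphenoxy)-3-(tert-butyldimethylsilyloxy)propanoate
Product: 5 (S)-2-(4-bromo-2,6-dimethoxyphenoxy)-3-(tert-butyldimethylsilyloxy)-N-methoxy-N-methylpropanamide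
Conditions: MeNHOMe·HCl, i-PrMgCl, THF, –20 °C
Reagents that add atoms: N,O-dimethylhydroxylamine hydrochloride, CNOC.Cl
Why: Weinreb amide formation by aminolysis of the ester with the chloromagnesium amide, fast enough at low temperature to outrun enolisation of the α-aryloxy centre and leaving the electron-rich aryl bromide untouched.

Step 4
Reactants: 6 4-bromo-2-methoxyphenol
Product: 7 (4-bromo-2-methoxyphenoxy)triisopropylsilane
Conditions: TIPSCl, imidazole, DMF, rt
Reagents that add atoms: triisopropylsilyl chloride, CC(C)[Si](Cl)(C(C)C)C(C)C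
Why: Phenol silylation; the bulky aryl silyl ether is chosen to survive Grignard and organolithium reagents, hydride and carbonate, and to leave with fluoride at the end.

Step 5
Reactants: 7 (4-bromo-2-methoxyphenoxy)triisopropylsilane; 5 (S)-2-(4-bromo-2,6-dimethoxyphenoxy)-3-(tert-butyldimethylsilyloxy)-N-methoxy-N-methylpropanamide
Product: 9 (S)-2-(4-bromo-2,6-dimethoxyphenoxy)-3-(tert-butyldimethylsilyloxy)-1-[3-methoxy-4-(triisopropylsilyloxy)phenyl]propan-1-one, via arylmagnesium bromide 8 (not isolated)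
Conditions: 7, Mg turnings, THF, 40 °C; then 5, THF, 0 °C; aq. NH4Cl
Reagents that add atoms: none
Why: Weinreb ketone synthesis, in which the chelated tetrahedral adduct stops at the ketone stage and shields C8'' from enolisation until the quench, and an aryl Grignard reagent does not exchange with the ring B bromide.

Step 6
Reactants: 9 (S)-2-(4-bromo-2,6-dimethoxyphenoxy)-3-(tert-butyldimethylsilyloxy)-1-[3-methoxy-4-(triisopropylsilyloxy)phenyl]propan-1-one
Product: 10 (1R,2S)-2-(4-bromo-2,6-dimethoxyphenoxy)-3-(tert-butyldimethylsilyloxy)-1-[3-methoxy-4-(triisopropylsilyloxy)phenyl]propan-1-ol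
Conditions: Zn(BH4)2, Et2O, –30 to 0 °C; aq. NH4Cl
Reagents that add atoms: none
Why: Chelation-controlled (Cram chelate) hydride reduction: zinc bridges the carbonyl oxygen and the α-aryloxy oxygen (the silyl ether does not chelate) and hydride enters past the small hydrogen, which should give the anti (erythro) alcohol, that is 7''R next to 8''S.

Step 7
Reactants: 10 (1R,2S)-2-(4-bromo-2,6-dimethoxyphenoxy)-3-(tert-butyldimethylsilyloxy)-1-[3-methoxy-4-(triisopropylsilyloxy)phenyl]propan-1-ol
Product: 11 Ar*–Br, the 1-O-tert-butyldimethylsilyl ether of 10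
Conditions: TBSOTf, 2,6-lutidine, CH2Cl2, 0 °C
Reagents that add atoms: tert-butyldimethylsilyl trifluoromethanesulfonate, CC(C)(C)[Si](C)(C)OS(=O)(=O)C(F)(F)F
Why: Silyl triflate silylation of the hindered secondary benzylic alcohol, needed so that no acidic proton remains for the lithiation that follows.

Step 8
Reactants: 11 Ar*–Br
Product: 13 Ar*–CHO (4-substituted 3,5-dimethoxybenzaldehyde), via aryllithium 12 (not isolated)
Conditions: n-BuLi, THF, –78 °C; DMF, –78 to 0 °C; aq. NH4Cl
Reagents that add atoms: N,N-dimethylformamide, CN(C)C=O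
Why: Bromine–lithium exchange is faster than any ortho-lithiation at –78 °C, and trapping with DMF (Bouveault aldehyde synthesis) gives the aldehyde whose carbon becomes C2.

Step 9
Reactants: 14 2-(2-bromo-3-methoxyphenyl)acetic acid; 15 (R)-4-isopropyloxazolidin-2-one
Product: 17 (R)-3-[2-(2-bromo-3-methoxyphenyl)acetyl]-4-isopropyloxazolidin-2-one, via mixed pivalic anhydride 16 (not isolated)
Conditions: PivCl, Et3N, THF, –20 °C; then 15, LiCl, rt
Reagents that add atoms: none
Why: N-acylation of the oxazolidinone through the mixed anhydride, attacked at the less hindered arylacetyl carbonyl; the isopropyl auxiliary has no arene that could compete in the borylation of step 10.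

Step 10
Reactants: 17 (R)-3-[2-(2-bromo-3-methoxyphenyl)acetyl]-4-isopropyloxazolidin-2-one
Product: 18 (R)-3-{2-[2-bromo-3-methoxy-5-(4,4,5,5-tetramethyl-1,3,2-dioxaborolan-2-yl)phenyl]acetyl}-4-isopropyloxazolidin-2-one
Conditions: B2pin2 (1.0 equiv), [Ir(OMe)(cod)]2 (1.5 mol%), 4,4'-di-tert-butyl-2,2'-bipyridine (3 mol%), THF, 70 °C
Reagents that add atoms: bis(pinacolato)diboron, CC1(C)OB(OC1(C)C)B1OC(C)(C)C(C)(C)O1
Why: Iridium-catalysed aromatic C–H borylation is sterically controlled, and in this 1,2,3-trisubstituted ring only C5 (para to bromine) has no ortho substituent; aryl bromides and imides are tolerated.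

Step 11
Reactants: 18 aryl pinacol boronate; 19 methyl acrylate
Product: 20 methyl 3-{4-bromo-3-methoxy-5-[2-((R)-4-isopropyl-2-oxooxazolidin-3-yl)-2-oxoethyl]phenyl}propanoate
Conditions: 19 (3 equiv), [Rh(OH)(cod)]2 (2.5 mol%), dioxane/H2O 10:1, 60 °C
Reagents that add atoms: none
Why: Rhodium-catalysed conjugate addition of an aryl boronate to an acrylate (Hayashi–Miyaura reaction); monovalent rhodium does not insert into the aryl bromide, and the base-free hydroxo complex spares the imide.

Step 12
Reactants: 20 methyl 3-{4-bromo-3-methoxy-5-[2-((R)-4-isopropyl-2-oxooxazolidin-3-yl)-2-oxoethyl]phenyl}propanoate; 13 Ar*–CHO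
Product: 21 (R)-3-{(2S,3R)-3-Ar*-2-[2-bromo-3-methoxy-5-(3-methoxy-3-oxopropyl)phenyl]-3-(trimethylsilyloxy)propanoyl}-4-isopropyloxazolidin-2-one
Conditions: MgCl2 (20 mol%), Et3N, TMSCl, EtOAc, rt; filtration through deactivated silica
Reagents that add atoms: chlorotrimethylsilane, C[Si](C)(C)Cl
Why: Evans magnesium-catalysed anti-aldol: soft enolisation gives the chelated Z-magnesium enolate, the non-enolisable aldehyde adds to the face opposite the isopropyl group (the sense of an Evans alkylation) through a boat transition state that leads to the anti adduct, and silylation of the aldolate turns the metal over and blocks retro-aldol, which should set the future C3 and C2 (both R in the ring).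

Step 13
Reactants: 21 silylated anti-aldol adduct
Product: 23 (1R,2R)-1-Ar*-2-[2-bromo-5-(3-hydroxypropyl)-3-methoxyphenyl]propane-1,3-diol, via trimethylsilyl ether diol 22 (not isolated)
Conditions: LiBH4, MeOH (2 equiv), THF, 0 °C to rt; aq. NH4Cl; then AcOH/H2O/THF, rt
Reagents that add atoms: none
Why: Reductive cleavage of the N-acyl oxazolidinone and reduction of the methyl ester by LiBH4 give both primary alcohols in one operation while the silyl ether rules out retro-aldol, and the labile trimethylsilyl ether is then hydrolysed by dilute acetic acid without loss of the bulkier silyl groups.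

Step 14
Reactants: 23 triol
Product: 24 (1R,2R)-1-Ar*-2-{2-bromo-5-[3-(tert-butyldimethylsilyloxy)propyl]-3-methoxyphenyl}-3-(tert-butyldimethylsilyloxy)propan-1-ol
Conditions: TBSCl (2.2 equiv), imidazole, CH2Cl2, 0 °C
Reagents that add atoms: tert-butyldimethylsilyl chloride, CC(C)(C)[Si](C)(C)Cl
Why: Selective silylation of the two primary hydroxyls over the hindered secondary benzylic one, which leaves the C2–OH as the only nucleophile for ring closure.

Step 15
Reactants: 24 bromo alcohol
Product: 25 (2R,3R)-2-Ar*-3-(tert-butyldimethylsilyloxymethyl)-5-[3-(tert-butyldimethylsilyloxy)propyl]-7-methoxy-2,3-dihydrobenzofuran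
Conditions: Pd(OAc)2 (5 mol%), 2-(di-tert-butylphosphino)-1,1'-binaphthyl (6 mol%), Cs2CO3, toluene, 70 °C
Reagents that add atoms: none
Why: Zerovalent palladium formed from Pd(OAc)2 and the bulky phosphine inserts into the C7a–Br bond, carbonate exchanges bromide for the C2 alkoxide to give a six-membered aryl palladium alkoxide (Pd–C7a–C3a–C3–C2–O), and C–O reductive elimination forms O1–C7a. The closest known reaction is the Buchwald–Hartwig-type intramolecular etherification of 2-(2-bromoaryl)-1-arylethanols to 2-aryl-2,3-dihydrobenzofurans. The five-membered ring (O1, C2, C3, C3a, C7a) closes by reductive elimination from this palladacycle onto the sp2 carbon C7a, with no substitution event at C2. No new stereocentre is made: C2 and C3 keep the anti configuration fixed in step 12 and so end up cis on the ring, the arrangement that a closure at C2 through the benzylic cation would lose to the trans isomer. The step needs chemoselectivity among three hydroxyls (both primary ones are silylated, and the C3 CH2OH could otherwise also reach C7a in a five-membered closure), site selectivity on ring A (only C7a carries a halogen, so C4 is not an option) and reductive elimination faster than β-hydride elimination of the benzylic alkoxide (favoured by the hindered electron-rich phosphine and the two ortho substituents at C7a). Ring A carries no electron-withdrawing group, so C3–H stays non-acidic under carbonate, and the silyl ethers tolerate the mild base.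

Step 16
Reactants: 25 protected cis-dihydrobenzofuran
Product: 26 (1R,2S)-1-(4-hydroxy-3-methoxyphenyl)-2-{4-[(2R,3R)-3-(hydroxymethyl)-5-(3-hydroxypropyl)-7-methoxy-2,3-dihydrobenzofuran-2-yl]-2,6-dimethoxyphenoxy}propane-1,3-diol (CNP0301567.1)
Conditions: TBAF (6 equiv), AcOH (6 equiv), THF, 0 °C to rt
Reagents that add atoms: none
Why: Fluoride-driven cleavage of all five silyl ethers (four alkyl tert-butyldimethylsilyl, one aryl triisopropylsilyl) in one operation, buffered with acetic acid so that neither the acid-labile cis benzylic ether at C2 nor the p-hydroxybenzylic alcohol at C7'' meets strong acid or base; no stereocentre is involved.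

**Compound list**
1 | methyl (R)-2,3-dihydroxypropanoate | COC(=O)[C@H](O)CO | starting material
2 | methyl (R)-3-(tert-butyldimethylsilyloxy)-2-hydroxypropanoate | COC(=O)[C@H](O)CO[Si](C)(C)C(C)(C)C | intermediate
3 | 4-bromo-2,6-dimethoxyphenol | COc1cc(Br)cc(OC)c1O | starting material
4 | methyl (S)-2-(4-bromo-2,6-dimethoxyphenoxy)-3-(tert-butyldimethylsilyloxy)propanoate | COC(=O)[C@H](CO[Si](C)(C)C(C)(C)C)Oc1c(OC)cc(Br)cc1OC | intermediate
5 | (S)-2-(4-bromo-2,6-dimethoxyphenoxy)-3-(tert-butyldimethylsilyloxy)-N-methoxy-N-methylpropanamide | CON(C)C(=O)[C@H](CO[Si](C)(C)C(C)(C)C)Oc1c(OC)cc(Br)cc1OC | intermediate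
6 | 4-bromo-2-methoxyphenol | COc1cc(Br)ccc1O | starting material
7 | (4-bromo-2-methoxyphenoxy)triisopropylsilane | COc1cc(Br)ccc1O[Si](C(C)C)(C(C)C)C(C)C | intermediate
8 | [3-methoxy-4-(triisopropylsilyloxy)phenyl]magnesium bromide (not isolated) | COc1cc([Mg]Br)ccc1O[Si](C(C)C)(C(C)C)C(C)C | intermediate
9 | (S)-2-(4-bromo-2,6-dimethoxyphenoxy)-3-(tert-butyldimethylsilyloxy)-1-[3-methoxy-4-(triisopropylsilyloxy)phenyl]propan-1-one | COc1cc(C(=O)[C@H](CO[Si](C)(C)C(C)(C)C)Oc2c(OC)cc(Br)cc2OC)ccc1O[Si](C(C)C)(C(C)C)C(C)C | intermediate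
10 | (1R,2S)-2-(4-bromo-2,6-dimethoxyphenoxy)-3-(tert-butyldimethylsilyloxy)-1-[3-methoxy-4-(triisopropylsilyloxy)phenyl]propan-1-ol | COc1cc([C@@H](O)[C@H](CO[Si](C)(C)C(C)(C)C)Oc2c(OC)cc(Br)cc2OC)ccc1O[Si](C(C)C)(C(C)C)C(C)C | intermediate
11 | Ar*–Br: 1-O-tert-butyldimethylsilyl ether of 10, (1R,2S) | COc1cc([C@@H](O[Si](C)(C)C(C)(C)C)[C@H](CO[Si](C)(C)C(C)(C)C)Oc2c(OC)cc(Br)cc2OC)ccc1O[Si](C(C)C)(C(C)C)C(C)C | intermediate
12 | Ar*–Li, aryllithium from 11 (not isolated) | COc1cc([C@@H](O[Si](C)(C)C(C)(C)C)[C@H](CO[Si](C)(C)C(C)(C)C)Oc2c(OC)cc([Li])cc2OC)ccc1O[Si](C(C)C)(C(C)C)C(C)C | intermediate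
13 | Ar*–CHO: 4-{[(1R,2S)-1,3-bis(tert-butyldimethylsilyloxy)-1-[3-methoxy-4-(triisopropylsilyloxy)phenyl]propan-2-yl]oxy}-3,5-dimethoxybenzaldehyde | COc1cc([C@@H](O[Si](C)(C)C(C)(C)C)[C@H](CO[Si](C)(C)C(C)(C)C)Oc2c(OC)cc(C=O)cc2OC)ccc1O[Si](C(C)C)(C(C)C)C(C)C | intermediate
14 | 2-(2-bromo-3-methoxyphenyl)acetic acid | COc1cccc(CC(=O)O)c1Br | starting material
15 | (R)-4-isopropyloxazolidin-2-one | CC(C)[C@@H]1COC(=O)N1 | starting material
16 | 2-(2-bromo-3-methoxyphenyl)acetic pivalic anhydride (not isolated) | COc1cccc(CC(=O)OC(=O)C(C)(C)C)c1Br | intermediate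
17 | (R)-3-[2-(2-bromo-3-methoxyphenyl)acetyl]-4-isopropyloxazolidin-2-one | COc1cccc(CC(=O)N2[C@H](C(C)C)COC2=O)c1Br | intermediate
18 | (R)-3-{2-[2-bromo-3-methoxy-5-(4,4,5,5-tetramethyl-1,3,2-dioxaborolan-2-yl)phenyl]acetyl}-4-isopropyloxazolidin-2-one | COc1cc(B2OC(C)(C)C(C)(C)O2)cc(CC(=O)N2[C@H](C(C)C)COC2=O)c1Br | intermediate
19 | methyl acrylate | C=CC(=O)OC | starting material
20 | methyl 3-{4-bromo-3-methoxy-5-[2-((R)-4-isopropyl-2-oxooxazolidin-3-yl)-2-oxoethyl]phenyl}propanoate | COC(=O)CCc1cc(OC)c(Br)c(CC(=O)N2[C@H](C(C)C)COC2=O)c1 | intermediate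
21 | (R)-3-{(2S,3R)-3-Ar*-2-[2-bromo-3-methoxy-5-(3-methoxy-3-oxopropyl)phenyl]-3-(trimethylsilyloxy)propanoyl}-4-isopropyloxazolidin-2-one | COc1cc([C@@H](O[Si](C)(C)C(C)(C)C)[C@H](CO[Si](C)(C)C(C)(C)C)Oc2c(OC)cc([C@H](O[Si](C)(C)C)[C@H](c3cc(CCC(=O)OC)cc(OC)c3Br)C(=O)N3[C@H](C(C)C)COC3=O)cc2OC)ccc1O[Si](C(C)C)(C(C)C)C(C)C | intermediate
22 | (2R,3R)-3-Ar*-2-[2-bromo-5-(3-hydroxypropyl)-3-methoxyphenyl]-3-(trimethylsilyloxy)propan-1-ol (not isolated) | COc1cc([C@@H](O[Si](C)(C)C(C)(C)C)[C@H](CO[Si](C)(C)C(C)(C)C)Oc2c(OC)cc([C@H](O[Si](C)(C)C)[C@H](c3cc(CCCO)cc(OC)c3Br)CO)cc2OC)ccc1O[Si](C(C)C)(C(C)C)C(C)C | intermediate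
23 | (1R,2R)-1-Ar*-2-[2-bromo-5-(3-hydroxypropyl)-3-methoxyphenyl]propane-1,3-diol | COc1cc([C@@H](O[Si](C)(C)C(C)(C)C)[C@H](CO[Si](C)(C)C(C)(C)C)Oc2c(OC)cc([C@H](O)[C@H](c3cc(CCCO)cc(OC)c3Br)CO)cc2OC)ccc1O[Si](C(C)C)(C(C)C)C(C)C | intermediate
24 | (1R,2R)-1-Ar*-2-{2-bromo-5-[3-(tert-butyldimethylsilyloxy)propyl]-3-methoxyphenyl}-3-(tert-butyldimethylsilyloxy)propan-1-ol | COc1cc([C@@H](O[Si](C)(C)C(C)(C)C)[C@H](CO[Si](C)(C)C(C)(C)C)Oc2c(OC)cc([C@H](O)[C@H](c3cc(CCCO[Si](C)(C)C(C)(C)C)cc(OC)c3Br)CO[Si](C)(C)C(C)(C)C)cc2OC)ccc1O[Si](C(C)C)(C(C)C)C(C)C | intermediate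
25 | (2R,3R)-2-Ar*-3-(tert-butyldimethylsilyloxymethyl)-5-[3-(tert-butyldimethylsilyloxy)propyl]-7-methoxy-2,3-dihydrobenzofuran | COc1cc([C@@H](O[Si](C)(C)C(C)(C)C)[C@H](CO[Si](C)(C)C(C)(C)C)Oc2c(OC)cc([C@@H]3Oc4c(OC)cc(CCCO[Si](C)(C)C(C)(C)C)cc4[C@@H]3CO[Si](C)(C)C(C)(C)C)cc2OC)ccc1O[Si](C(C)C)(C(C)C)C(C)C | intermediate
26 | (1R,2S)-1-(4-hydroxy-3-methoxyphenyl)-2-{4-[(2R,3R)-3-(hydroxymethyl)-5-(3-hydroxypropyl)-7-methoxy-2,3-dihydrobenzofuran-2-yl]-2,6-dimethoxyphenoxy}propane-1,3-diol | COc1cc([C@@H](O)[C@H](CO)Oc2c(OC)cc([C@@H]3Oc4c(OC)cc(CCCO)cc4[C@@H]3CO)cc2OC)ccc1O | target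

**Step count and risks**
Total: 16 steps. Longest linear sequence: 12 steps (steps 1, 2, 3, 5, 6, 7, 8, 12, 13, 14, 15, 16).

Steps most likely to fail:

1. Step 12. The electron-rich aldehyde may convert sluggishly, and reversible addition before silylation may erode the anti and facial selectivity. The fallback sets out from 20 and 13 and replaces the catalytic soft-enolisation manifold by a stoichiometric open-transition-state aldol. Imide 20 is converted into its chelated dibutylboron enolate (Bu2BOTf, i-Pr2NEt, CH2Cl2, –78 °C) and treated with 13 precomplexed with Et2AlCl. Attack on the enolate face opposite the isopropyl group, in the open transition state, should give the free anti-aldol adduct F1, the desilylated form of 21. Reduction of F1 with LiBH4 rejoins the route at 23.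

2. Step 15. Oxidative addition at the doubly ortho-substituted C7a–Br may be slow, and the secondary benzylic palladium alkoxide may undergo β-hydride elimination, oxidising C2–OH and removing the halogen. The fallback sets out from 24 and moves the closure to copper, whose alkoxides do not readily eliminate. Aromatic Finkelstein exchange (CuI, NaI, trans-N,N'-dimethylcyclohexane-1,2-diamine, dioxane, 110 °C) should give the aryl iodide F2. Ullmann etherification of F2 (CuI, 3,4,7,8-tetramethyl-1,10-phenanthroline, Cs2CO3, toluene, 110 °C) closes the same O1–C7a bond with the same retention and rejoins the route at 25.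

3. Step 6. The crowded 2,6-dimethoxyaryl ether oxygen may chelate zinc incompletely, giving poor facial selectivity at C7''. The fallback sets out from 9 and replaces substrate (chelate) control by catalyst control: Noyori transfer hydrogenation with RuCl(p-cymene)[(S,S)-TsDPEN] in HCO2H/Et3N, where the catalyst reads the aryl ketone face and should deliver the 7''R alcohol. It rejoins the route at 10 directly, with no new compound on the way (F0).

Further compounds
F1 | step 12 | (R)-3-{(2S,3R)-3-Ar*-2-[2-bromo-3-methoxy-5-(3-methoxy-3-oxopropyl)phenyl]-3-hydroxypropanoyl}-4-isopropyloxazolidin-2-one | COc1cc([C@@H](O[Si](C)(C)C(C)(C)C)[C@H](CO[Si](C)(C)C(C)(C)C)Oc2c(OC)cc([C@H](O)[C@H](c3cc(CCC(=O)OC)cc(OC)c3Br)C(=O)N3[C@H](C(C)C)COC3=O)cc2OC)ccc1O[Si](C(C)C)(C(C)C)C(C)C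
F2 | step 15 | (1R,2R)-1-Ar*-2-{5-[3-(tert-butyldimethylsilyloxy)propyl]-2-iodo-3-methoxyphenyl}-3-(tert-butyldimethylsilyloxy)propan-1-ol | COc1cc([C@@H](O[Si](C)(C)C(C)(C)C)[C@H](CO[Si](C)(C)C(C)(C)C)Oc2c(OC)cc([C@H](O)[C@H](c3cc(CCCO[Si](C)(C)C(C)(C)C)cc(OC)c3I)CO[Si](C)(C)C(C)(C)C)cc2OC)ccc1O[Si](C(C)C)(C(C)C)C(C)C
F0 | step 6 | none | none
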